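The tetrahydrofuran ring (O1, C2–C5) of the target has at C2 a benzylic ether carbon bonded to C3, which carries a carboxyl-derived CH2OH arm. The route therefore rests on making the C2–C3 bond by insertion of a rhodium carbene centred on C3 into a C–H bond of an O1–CH2–aryl ether. In one operation this closes the ring and sets C2 (C3 follows by equilibration), leaving a C4 arylidene that later becomes the aroyl group. The precursor is a Z vinyldiazoacetate whose vinyl carbon (C4) carries the diazo ester, the CH2–O–CH2–aryl arm and an arylidene whose aryl ring is held trans to the diazo carbon.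

Key step: step 6

Remark: the sense of induction of Rh2(PTTL)4 at C2 is to be established on the first run; the enantiomer that gives 2S is used and nothing else depends on the choice.

Ring atoms are numbered O1, C2 (aryl), C3, C4, C5 throughout, as in the target. Rh2(PTTL)4 is dirhodium tetrakis(N-phthaloyl-tert-leucinate).

Step 1
Reactants: 1 3-(benzyloxy)-4-methoxybenzyl alcohol
Product: 2 3-(benzyloxy)-4-methoxybenzyl chloride
Conditions: SOCl2 (1.2 equiv), CH2Cl2, 0 °C → rt
Reagents that add atoms: thionyl chloride, O=S(Cl)Cl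
Why: Chlorodehydroxylation through the chlorosulfite is fast for an electron-rich benzylic alcohol and leaves the aryl benzyl ether untouched.

Step 2
Reactants: 1 3-(benzyloxy)-4-methoxybenzyl alcohol; 3 methyl 4-chloro-3-oxobutanoate
Product: 4 methyl 4-{[3-(benzyloxy)-4-methoxybenzyl]oxy}-3-oxobutanoate
Conditions: NaH (2.2 equiv), THF, 0 °C → rt; aq NH4Cl
Reagents that add atoms: none
Why: Williamson ether synthesis in which the second equivalent of NaH masks the active methylene as its enolate, so the benzylic alkoxide displaces only the primary chloride next to the ketone.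

Step 3
Reactants: 4 methyl 4-{[3-(benzyloxy)-4-methoxybenzyl]oxy}-3-oxobutanoate
Product: 5 methyl (2Z)-4-{[3-(benzyloxy)-4-methoxybenzyl]oxy}-3-{[(trifluoromethyl)sulfonyl]oxy}but-2-enoate
Conditions: Tf2O, aq LiOH, toluene, 5 °C
Reagents that add atoms: trifluoromethanesulfonic anhydride, O=S(=O)(OS(=O)(=O)C(F)(F)F)C(F)(F)F
Why: Enol triflate formation by O-sulfonylation of the chelated lithium enolate of the β-keto ester, which forms only at the far more acidic C2 methylene; the alkene geometry is of no later consequence.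

Step 4
Reactants: 2 3-(benzyloxy)-4-methoxybenzyl chloride; 5 methyl (2Z)-4-{[3-(benzyloxy)-4-methoxybenzyl]oxy}-3-{[(trifluoromethyl)sulfonyl]oxy}but-2-enoate
Product: 7 methyl (2E)-4-[3-(benzyloxy)-4-methoxyphenyl]-3-({[3-(benzyloxy)-4-methoxybenzyl]oxy}methyl)but-2-enoate, via benzylic zinc chloride 6 (not isolated)
Conditions: Zn dust, LiCl, THF, rt; then 5, Pd(PPh3)4 (3 mol %), THF, rt → 50 °C
Reagents that add atoms: none
Why: LiCl-assisted zinc insertion into the benzylic chloride followed by Negishi cross-coupling with the activated β-triflyloxy acrylate forms the sp3–sp2 bond and tolerates the ester and both ethers.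

Step 5
Reactants: 7 methyl (2E)-4-[3-(benzyloxy)-4-methoxyphenyl]-3-({[3-(benzyloxy)-4-methoxybenzyl]oxy}methyl)but-2-enoate
Product: 8 methyl (3Z)-4-[3-(benzyloxy)-4-methoxyphenyl]-3-({[3-(benzyloxy)-4-methoxybenzyl]oxy}methyl)-2-diazobut-3-enoate
Conditions: p-ABSA (1.3 equiv), DBU (1.5 equiv), MeCN, 0 °C → rt; product kept cold and used at once
Reagents that add atoms: 4-acetamidobenzenesulfonyl azide (p-ABSA), CC(=O)Nc1ccc(cc1)S(=O)(=O)N=[N+]=[N-]
Why: Regitz diazo transfer through the extended enolate, in which DBU removes the benzylic γ-hydrogen and the dienolate attacks the sulfonyl azide at C2; allylic strain should place the aryl ring trans to the planar diazo ester unit (Z), and any E isomer is removed by chromatography.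

Step 6
Reactants: 8 methyl (3Z)-4-[3-(benzyloxy)-4-methoxyphenyl]-3-({[3-(benzyloxy)-4-methoxybenzyl]oxy}methyl)-2-diazobut-3-enoate
Product: 10 methyl (2S,3S,4Z)-2-[3-(benzyloxy)-4-methoxyphenyl]-4-[3-(benzyloxy)-4-methoxybenzylidene]tetrahydrofuran-3-carboxylate, via 2,3-cis ester 9 (not isolated)
Conditions: the appropriate enantiomer of Rh2(PTTL)4 (1 mol %), toluene, −60 °C → 0 °C, slow addition of 8; then NaOMe (0.2 equiv), MeOH, 0 °C
Reagents that add atoms: none
Why: The dirhodium carboxylate expels N2 from 8 to give a donor/acceptor vinylcarbene centred on C3, which takes a hydride-like C–H bond of the O1–CH2–aryl group five atoms away in a concerted, asynchronous insertion that forms C2–C3. The closest known reaction type is the dirhodium-catalysed intramolecular C–H insertion of aryl diazoacetates into benzylic ether C–H bonds, which gives 2-aryl-2,3-dihydrobenzofuran-3-carboxylates, cis-selectively with this catalyst class. The tetrahydrofuran closes by 1,5 C–H insertion, the carbene carbon and the C–H carbon becoming the adjacent ring atoms C3 and C2, with the vinyl carbon (C4) and the allylic O–CH2 (C5) as tether. C2 is set by the chiral carboxylate pocket, which selects one of the two enantiotopic benzylic hydrogens; C3 is set under thermodynamic control when catalytic NaOMe equilibrates the kinetic cis ester 9 through its doubly activated C3–H, so that the ester lies trans to the C2 aryl group. The step needs chemoselectivity for the 1,5 site over cyclopropene closure, attack on an arene and 1,2-shift. This is secured by the C–H bond activated by both the ether oxygen and the p-methoxyaryl ring, by the absence of a hydrogen on the vinyl carbon, and by the Z alkene, which holds the electron-rich arylidene ring away from the carbene carbon so that it cannot close to an indene.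

Step 7
Reactants: 10 methyl (2S,3S,4Z)-2-[3-(benzyloxy)-4-methoxyphenyl]-4-[3-(benzyloxy)-4-methoxybenzylidene]tetrahydrofuran-3-carboxylate
Product: 11 {(2S,3R,4Z)-2-[3-(benzyloxy)-4-methoxyphenyl]-4-[3-(benzyloxy)-4-methoxybenzylidene]tetrahydrofuran-3-yl}methanol
Conditions: i-Bu2AlH (2.5 equiv), CH2Cl2, −78 °C → 0 °C; aq potassium sodium tartrate
Reagents that add atoms: none
Why: Hydride reduction of the ester to the primary alcohol with a non-basic aluminium hydride leaves the C3 stereocentre and the arylidene untouched.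

Step 8
Reactants: 11 {(2S,3R,4Z)-2-[3-(benzyloxy)-4-methoxyphenyl]-4-[3-(benzyloxy)-4-methoxybenzylidene]tetrahydrofuran-3-yl}methanol
Product: 12 (S)-[3-(benzyloxy)-4-methoxyphenyl]{(2S,3R,4R)-2-[3-(benzyloxy)-4-methoxyphenyl]-3-(hydroxymethyl)tetrahydrofuran-4-yl}methanol (expected major diastereomer)
Conditions: BH3·THF (3 equiv), THF, 0 °C → rt; then NaOH, H2O2, 0 °C → rt
Reagents that add atoms: hydrogen peroxide, OO
Why: Hydroboration–oxidation places boron on the less substituted benzylic alkene carbon and hydrogen on C4 by syn addition from the face opposite the C3 substituent, and oxidation with retention gives the benzylic alcohol; the C4 and carbinol configurations are corrected or erased in step 9, so a diastereomer mixture is acceptable.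

Step 9
Reactants: 12 (S)-[3-(benzyloxy)-4-methoxyphenyl]{(2S,3R,4R)-2-[3-(benzyloxy)-4-methoxyphenyl]-3-(hydroxymethyl)tetrahydrofuran-4-yl}methanol
Product: 14 [3-(benzyloxy)-4-methoxyphenyl]{(2S,3R,4S)-2-[3-(benzyloxy)-4-methoxyphenyl]-3-(hydroxymethyl)tetrahydrofuran-4-yl}methanone, via 3,4-cis ketone 13 (not isolated)
Conditions: MnO2 (activated, excess), CH2Cl2, rt; filter, concentrate; K2CO3, MeOH, rt
Reagents that add atoms: none
Why: MnO2 oxidises only the electron-rich benzylic alcohol, and base then equilibrates C4 through the enolate to the all-trans ketone, the thermodynamic isomer; ring opening by β-elimination of O1 is the reverse of a 5-endo-trig closure and is stereoelectronically disfavoured.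

Step 10
Reactants: 14 [3-(benzyloxy)-4-methoxyphenyl]{(2S,3R,4S)-2-[3-(benzyloxy)-4-methoxyphenyl]-3-(hydroxymethyl)tetrahydrofuran-4-yl}methanone
Product: 15 (3-hydroxy-4-methoxyphenyl)[(2S,3R,4S)-2-(3-hydroxy-4-methoxyphenyl)-3-(hydroxymethyl)tetrahydrofuran-4-yl]methanone (CNP0234761.1)
Conditions: H2 (1 atm), 10% Pd/C, EtOAc, rt, stopped when 14 is consumed
Reagents that add atoms: none
Why: Catalytic hydrogenolysis cleaves aryl benzyl ethers much faster than it reduces an electron-rich aryl ketone or the cyclic benzylic ether at C2, and no stereocentre is affected.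

Compound list

1 | 3-(benzyloxy)-4-methoxybenzyl alcohol (O-benzylisovanillyl alcohol) | COc1ccc(CO)cc1OCc1ccccc1 | starting material
2 | 3-(benzyloxy)-4-methoxybenzyl chloride | COc1ccc(CCl)cc1OCc1ccccc1 | intermediate
3 | methyl 4-chloro-3-oxobutanoate (methyl 4-chloroacetoacetate) | COC(=O)CC(=O)CCl | starting material
4 | methyl 4-{[3-(benzyloxy)-4-methoxybenzyl]oxy}-3-oxobutanoate | COC(=O)CC(=O)COCc1ccc(OC)c(OCc2ccccc2)c1 | intermediate
5 | methyl (2Z)-4-{[3-(benzyloxy)-4-methoxybenzyl]oxy}-3-{[(trifluoromethyl)sulfonyl]oxy}but-2-enoate | COC(=O)/C=C(/COCc1ccc(OC)c(OCc2ccccc2)c1)OS(=O)(=O)C(F)(F)F | intermediate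
6 | [3-(benzyloxy)-4-methoxybenzyl]zinc chloride, THF solution with LiCl | COc1ccc(C[Zn]Cl)cc1OCc1ccccc1 | intermediate
7 | methyl (2E)-4-[3-(benzyloxy)-4-methoxyphenyl]-3-({[3-(benzyloxy)-4-methoxybenzyl]oxy}methyl)but-2-enoate | COC(=O)/C=C(/COCc1ccc(OC)c(OCc2ccccc2)c1)Cc1ccc(OC)c(OCc2ccccc2)c1 | intermediate
8 | methyl (3Z)-4-[3-(benzyloxy)-4-methoxyphenyl]-3-({[3-(benzyloxy)-4-methoxybenzyl]oxy}methyl)-2-diazobut-3-enoate; aryl trans to the diazo carbon | COC(=O)C(=[N+]=[N-])/C(COCc1ccc(OC)c(OCc2ccccc2)c1)=C/c1ccc(OC)c(OCc2ccccc2)c1 | intermediate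
9 | methyl (2S,3R,4Z)-2-[3-(benzyloxy)-4-methoxyphenyl]-4-[3-(benzyloxy)-4-methoxybenzylidene]tetrahydrofuran-3-carboxylate; 2,3-cis | COc1ccc(/C=C2\CO[C@H](c3ccc(OC)c(OCc4ccccc4)c3)[C@@H]2C(=O)OC)cc1OCc1ccccc1 | intermediate
10 | methyl (2S,3S,4Z)-2-[3-(benzyloxy)-4-methoxyphenyl]-4-[3-(benzyloxy)-4-methoxybenzylidene]tetrahydrofuran-3-carboxylate; 2,3-trans, aryl of the arylidene cis to C5 | COc1ccc(/C=C2\CO[C@H](c3ccc(OC)c(OCc4ccccc4)c3)[C@H]2C(=O)OC)cc1OCc1ccccc1 | intermediate
11 | {(2S,3R,4Z)-2-[3-(benzyloxy)-4-methoxyphenyl]-4-[3-(benzyloxy)-4-methoxybenzylidene]tetrahydrofuran-3-yl}methanol | COc1ccc(/C=C2\CO[C@H](c3ccc(OC)c(OCc4ccccc4)c3)[C@H]2CO)cc1OCc1ccccc1 | intermediate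
12 | (S)-[3-(benzyloxy)-4-methoxyphenyl]{(2S,3R,4R)-2-[3-(benzyloxy)-4-methoxyphenyl]-3-(hydroxymethyl)tetrahydrofuran-4-yl}methanol; 2,3-trans, 3,4-cis | COc1ccc([C@@H](O)[C@H]2CO[C@H](c3ccc(OC)c(OCc4ccccc4)c3)[C@H]2CO)cc1OCc1ccccc1 | intermediate
13 | [3-(benzyloxy)-4-methoxyphenyl]{(2S,3R,4R)-2-[3-(benzyloxy)-4-methoxyphenyl]-3-(hydroxymethyl)tetrahydrofuran-4-yl}methanone; 3,4-cis | COc1ccc(C(=O)[C@H]2CO[C@H](c3ccc(OC)c(OCc4ccccc4)c3)[C@H]2CO)cc1OCc1ccccc1 | intermediate
14 | [3-(benzyloxy)-4-methoxyphenyl]{(2S,3R,4S)-2-[3-(benzyloxy)-4-methoxyphenyl]-3-(hydroxymethyl)tetrahydrofuran-4-yl}methanone; all-trans | COc1ccc(C(=O)[C@@H]2CO[C@H](c3ccc(OC)c(OCc4ccccc4)c3)[C@H]2CO)cc1OCc1ccccc1 | intermediate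
15 | (3-hydroxy-4-methoxyphenyl)[(2S,3R,4S)-2-(3-hydroxy-4-methoxyphenyl)-3-(hydroxymethyl)tetrahydrofuran-4-yl]methanone | COc1ccc(C(=O)[C@@H]2CO[C@H](c3ccc(OC)c(O)c3)[C@H]2CO)cc1O | target

Total step count: 10. Longest linear sequence: 9 steps (steps 2 to 10, from 1 and 3); step 1 is a one-step branch.

Steps most likely to fail

Step 6. The chiral carboxylate pocket may not discriminate well enough between the two enantiotopic hydrogens of the O–CH2–aryl group, or may do so only at the cost of carbene diversion. The fallback moves the source of chirality from the catalyst to a classical resolution. It sets out from 8: the insertion is run with the achiral Rh2(esp)2 [dirhodium bis(α,α,α′,α′-tetramethyl-1,3-benzenedipropanoate)] in CH2Cl2 and the crude product is equilibrated with NaOMe as before, which should give the racemic 2,3-trans ester F1. Reduction with i-Bu2AlH gives the racemic alcohol F2, which is acylated with (1S)-camphanic chloride (Et3N, DMAP, CH2Cl2). The two diastereomeric esters are separated by chromatography or crystallisation, and the (2S,3R) camphanate F3 is cleaved with K2CO3 in MeOH to come back to the route at 11.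

Step 5. Deprotonation may occur on the O–CH2 side instead of the benzylic side, the alkene may form as a poorly separable E/Z mixture, or the vinyl diazo ester may be lost by electrocyclisation to a pyrazole while it stands with DBU. The fallback builds the diazo ester by aldol addition and dehydration at low temperature instead of diazo transfer. It sets out from 7: Lemieux–Johnson cleavage (OsO4 cat., NaIO4, 2,6-lutidine, dioxane–water) gives 1-[3-(benzyloxy)-4-methoxyphenyl]-3-{[3-(benzyloxy)-4-methoxybenzyl]oxy}propan-2-one F4. Addition of lithiated methyl diazoacetate (LDA, THF, −78 °C) gives the racemic tertiary β-hydroxy-α-diazo ester F5. Dehydration with POCl3 and Et3N at 0 °C, directed to the benzylic side by conjugation with the aryl ring, comes back to the route at 8 after separation of the Z isomer.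

Step 9. Oxidation of the hindered carbinol on the MnO2 surface may stall, and the 3,4-cis keto alcohol may be held back from epimerisation as a bicyclic hemiketal with the neighbouring CH2OH group. The fallback masks the primary hydroxyl, so that a homogeneous oxidant can be used and no hemiketal can form. It sets out from 12: selective silylation of the primary alcohol (TBSCl, imidazole, CH2Cl2, 0 °C) gives the mono-silyl ether F6. Dess–Martin periodinane gives the 3,4-cis ketone silyl ether F7, DBU in CH2Cl2 equilibrates it to the all-trans ketone silyl ether F8, and HF·pyridine in THF removes the silyl group to come back to the route at 14.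

Further compounds

F1 | step 6 | racemic methyl (2S*,3S*,4Z)-2-[3-(benzyloxy)-4-methoxyphenyl]-4-[3-(benzyloxy)-4-methoxybenzylidene]tetrahydrofuran-3-carboxylate (both enantiomers) | COc1ccc(/C=C2\CO[C@H](c3ccc(OC)c(OCc4ccccc4)c3)[C@H]2C(=O)OC)cc1OCc1ccccc1.COc1ccc(/C=C2\CO[C@@H](c3ccc(OC)c(OCc4ccccc4)c3)[C@@H]2C(=O)OC)cc1OCc1ccccc1
F2 | step 6 | racemic {(2S*,3R*,4Z)-2-[3-(benzyloxy)-4-methoxyphenyl]-4-[3-(benzyloxy)-4-methoxybenzylidene]tetrahydrofuran-3-yl}methanol (both enantiomers) | COc1ccc(/C=C2\CO[C@H](c3ccc(OC)c(OCc4ccccc4)c3)[C@H]2CO)cc1OCc1ccccc1.COc1ccc(/C=C2\CO[C@@H](c3ccc(OC)c(OCc4ccccc4)c3)[C@@H]2CO)cc1OCc1ccccc1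
F3 | step 6 | {(2S,3R,4Z)-2-[3-(benzyloxy)-4-methoxyphenyl]-4-[3-(benzyloxy)-4-methoxybenzylidene]tetrahydrofuran-3-yl}methyl (1S,4R)-camphanate | COc1ccc(/C=C2\CO[C@H](c3ccc(OC)c(OCc4ccccc4)c3)[C@H]2COC(=O)[C@@]23CC[C@@](C)(C(=O)O2)C3(C)C)cc1OCc1ccccc1
F4 | step 5 | 1-[3-(benzyloxy)-4-methoxyphenyl]-3-{[3-(benzyloxy)-4-methoxybenzyl]oxy}propan-2-one | COc1ccc(CC(=O)COCc2ccc(OC)c(OCc3ccccc3)c2)cc1OCc1ccccc1
F5 | step 5 | methyl 4-[3-(benzyloxy)-4-methoxyphenyl]-3-({[3-(benzyloxy)-4-methoxybenzyl]oxy}methyl)-2-diazo-3-hydroxybutanoate (racemic) | COC(=O)C(=[N+]=[N-])C(O)(COCc1ccc(OC)c(OCc2ccccc2)c1)Cc1ccc(OC)c(OCc2ccccc2)c1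
F6 | step 9 | (S)-[3-(benzyloxy)-4-methoxyphenyl]{(2S,3R,4R)-2-[3-(benzyloxy)-4-methoxyphenyl]-3-[(tert-butyldimethylsilyloxy)methyl]tetrahydrofuran-4-yl}methanol | COc1ccc([C@@H](O)[C@H]2CO[C@H](c3ccc(OC)c(OCc4ccccc4)c3)[C@H]2CO[Si](C)(C)C(C)(C)C)cc1OCc1ccccc1
F7 | step 9 | [3-(benzyloxy)-4-methoxyphenyl]{(2S,3R,4R)-2-[3-(benzyloxy)-4-methoxyphenyl]-3-[(tert-butyldimethylsilyloxy)methyl]tetrahydrofuran-4-yl}methanone | COc1ccc(C(=O)[C@H]2CO[C@H](c3ccc(OC)c(OCc4ccccc4)c3)[C@H]2CO[Si](C)(C)C(C)(C)C)cc1OCc1ccccc1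
F8 | step 9 | [3-(benzyloxy)-4-methoxyphenyl]{(2S,3R,4S)-2-[3-(benzyloxy)-4-methoxyphenyl]-3-[(tert-butyldimethylsilyloxy)methyl]tetrahydrofuran-4-yl}methanone | COc1ccc(C(=O)[C@@H]2CO[C@H](c3ccc(OC)c(OCc4ccccc4)c3)[C@H]2CO[Si](C)(C)C(C)(C)C)cc1OCc1ccccc1
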